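The enone ring of the target (C5–C6(=O)–C7=C8(CH3)–C9) shares C5 and C9 with the cyclobutane, and both carbons flank the cyclobutane carbon C10. With C10 as a carbonyl, the C6–C7–C8 bridge is therefore cut from the two α-carbons of a 3,3-disubstituted cyclobutanone. One operation, the reaction of a C2-symmetric pyrrolidine enamine of 3-methyl-3-(silyloxymethyl)cyclobutanone with (E)-crotonoyl chloride, forms C9–C8 and C5–C6, closes the bicyclo[3.1.1]heptane and fixes C4, C5 and C9. The C10 carbonyl then receives the seven-membered ring C from the arm on C4, and the enone is unmasked last.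

Key step: step 4

**Labels and remarks on the chemistry**

- Atom labels, used for every compound: C1 = CH–O(methacrylate), C2 = CH2, C3 = CH–O(isobutyrate), C4 = quaternary cyclobutane carbon (CH3), C5 = cyclobutane CH bonded to C6, C6 = C=O, C7 = CH=, C8 = C(CH3)=, C9 = cyclobutane CH bonded to C8, C10 = cyclobutane CH bonded to C11, C11 = C(CH3)2. The cyclobutane is C4–C5–C10–C9. The target is (1R,3R,4R,5R,9R,10S). The SMILES in the compound list are authoritative for configuration.
- Ring C is seven-membered: C4 and C10 are diagonal in the cyclobutane, so C3–C2–C1–C11 is a four-carbon bridge on the face opposite the enone bridge. It can only be closed from an arm on C4 that is anti to the enone bridge, hence the bridge must be laid syn to the C4 methyl. Dione 12 as drawn has this arrangement and the C4, C5 and C9 configuration of the target.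
- Assumption: the (2R,5R)-amine is taken as the matched antipode, on the steric model in which the crotonyl unit swings from nitrogen to the enamine carbon past the pyrrolidine carbon whose methyl points away. If experiment shows the opposite sense, the (2S,5S)-amine replaces 6 with nothing else changed.
- C6 is β to C10. Any intermediate with an oxygen on C10 and a free C6 ketone is a 2-acylcyclobutanol and would open by de Mayo-type retro-aldol cleavage. C6 is therefore held as a silyl enol ether from step 7 to step 15.
- The C8 stereocentre of 12–24 is expected as drawn (methyl toward C10) and vanishes in 25. Its hydrogen faces the C4 bridge, so the final desaturation is designed as an anti elimination.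
- Commercial starting materials: 1, 6, 7 and 16.

**Route**

Step 1
Reactants: 1 methyl 3,3-dimethoxycyclobutane-1-carboxylate
Product: 2 methyl 3,3-dimethoxy-1-methylcyclobutane-1-carboxylate
Conditions: LiN(iPr)2, THF, −78 °C; MeI, −78 °C → rt
Reagents that add atoms: iodomethane, CI
Why: Ester enolate alkylation at the only α-position, the ketone being shielded as its dimethyl ketal; no stereocentre is formed.

Step 2
Reactants: 2 methyl 3,3-dimethoxy-1-methylcyclobutane-1-carboxylate
Product: 3 (3,3-dimethoxy-1-methylcyclobutyl)methanol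
Conditions: LiAlH4, THF, 0 °C
Reagents that add atoms: none
Why: Hydride reduction of the ester to the neopentyl primary alcohol; the ketal is inert to LiAlH4.

Step 3
Reactants: 3 (3,3-dimethoxy-1-methylcyclobutyl)methanol
Product: 5 3-methyl-3-{[tri(propan-2-yl)silyl]oxymethyl}cyclobutan-1-one, via silyl ether ketal 4 (not isolated)
Conditions: TIPSCl, imidazole, DMF, rt; then 1 M HCl, THF, rt
Reagents that add atoms: chlorotri(propan-2-yl)silane, CC(C)[Si](Cl)(C(C)C)C(C)C; water, O
Why: Silylation of the primary alcohol followed in the same flask by acid hydrolysis of the dimethyl ketal, which the primary TIPS ether should survive, gives the achiral ketone with two enantiotopic α-CH2 groups.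

Step 4
Reactants: 5 3-methyl-3-{[tri(propan-2-yl)silyl]oxymethyl}cyclobutan-1-one; 6 (2R,5R)-2,5-dimethylpyrrolidine; 7 (2E)-but-2-enoyl chloride
Product: 12 (1R,4R,5R,7R)-4,7-dimethyl-7-{[tri(propan-2-yl)silyl]oxymethyl}bicyclo[3.1.1]heptane-2,6-dione, via enamine 8 (not isolated), via N-crotonoyl enammonium chloride 9 (not isolated), via ketene iminium chloride 10 (not isolated), via bicyclic keto iminium chloride 11 (not isolated)
Conditions: 6 (1.3 equiv), TsOH (1 mol %), 4 Å MS, cyclohexane, reflux; volatiles removed under Ar; 7 (1.05 equiv), MeCN, −30 → 50 °C; then AcOH/NaOAc buffer (pH 5), THF/H2O, 0 °C → rt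
Reagents that add atoms: (2E)-but-2-enoyl chloride (7), C/C=C/C(Cl)=O; water, O; (2R,5R)-2,5-dimethylpyrrolidine (6), C[C@@H]1CC[C@@H](C)N1 (carried by 8–11 only and released again)
Why: Proposed new method: N-acylation of enamine 8 by 7 gives acylammonium 9, a cationic aza-Claisen ([3,3]) shift then bonds the crotonyl β-carbon to C9 and leaves ketene–iminium 10, and after loss of the C5 proton that carbon attacks the ketene to give keto-iminium 11, which mild acid hydrolysis converts to 12. The closest known reaction is the α,α′-annulation of five- to eight-membered ketone enamines with acryloyl chlorides to bicyclo[3.n.1]alkanediones; a cyclobutanone enamine has not been used in it. The single ring closed is six-membered (C5–C6–C7–C8–C9–C10) and closes by 6-(enolendo)-exo-dig C-acylation of the less substituted enamine at the ketene carbon, necessarily cis across the four-membered ring, which sets C5 from C9. C9 is set in the [3,3] step on the ring face anti to the CH2OSi arm, so the bridge lies syn to the C4 methyl and C4 becomes stereogenic with the arm anti, while the chair transition state with the (E)-methyl pointing away from the ring places the C8 methyl toward C10. Which enantiotopic α-carbon reacts is decided by the C2-symmetric amine: on the open face only one of the two interconverting enamine regioisomers lets the crotonyl unit approach away from the neighbouring pyrrolidine methyl. The step thus needs face selectivity (arm bulk), α-carbon selectivity (auxiliary) and bridging in preference to open-chain acylation (the hindered amine disfavours the more substituted enamine and keeps C5 nucleophilic), and the blocked 3-position and inert silyl ether leave no other reactive site.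

Step 5
Reactants: 12 (1R,4R,5R,7R)-4,7-dimethyl-7-{[tri(propan-2-yl)silyl]oxymethyl}bicyclo[3.1.1]heptane-2,6-dione
Product: 13 (1R,4R,5R,7R)-7-(hydroxymethyl)-4,7-dimethylbicyclo[3.1.1]heptane-2,6-dione
Conditions: HF·pyridine, pyridine, THF, 0 °C → rt
Reagents that add atoms: none
Why: Fluoride desilylation under acidic buffering frees the primary alcohol without exposing the strained, non-enolisable 1,3-dione to a basic nucleophile that could open it by retro-Claisen cleavage.

Step 6
Reactants: 13 (1R,4R,5R,7R)-7-(hydroxymethyl)-4,7-dimethylbicyclo[3.1.1]heptane-2,6-dione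
Product: 14 (1R,4R,5R,7R)-4,7-dimethyl-2,6-dioxobicyclo[3.1.1]heptane-7-carbaldehyde
Conditions: Dess–Martin periodinane, NaHCO3, CH2Cl2, 0 °C → rt
Reagents that add atoms: none
Why: Dess–Martin oxidation of the neopentyl alcohol to the non-enolisable aldehyde under buffered neutral conditions that the dione should tolerate.

Step 7
Reactants: 14 (1R,4R,5R,7R)-4,7-dimethyl-2,6-dioxobicyclo[3.1.1]heptane-7-carbaldehyde
Product: 15 C6 tert-butyldimethylsilyl enol ether of 14 (C6=C7 double bond)
Conditions: TBSOTf, Et3N, CH2Cl2, −78 → 0 °C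
Reagents that add atoms: tert-butyldimethylsilyl trifluoromethanesulfonate, CC(C)(C)[Si](C)(C)OS(=O)(=O)C(F)(F)F
Why: Soft enolisation and O-silylation, regiospecific because C6 is the only enolisable carbonyl (C5 and C9 are bridgeheads, the aldehyde has no α-hydrogen), removes the β-carbonyl electron sink before C10 is attacked and marks C7 for the last step.

Step 8
Reactants: 15 C6 tert-butyldimethylsilyl enol ether of 14; 16 3-bromo-3-methylbutan-2-one
Product: 17 (3R)-β-hydroxy ketone whose arm on C4 is CH(OH)–CH2–C(=O)–CBr(CH3)2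
Conditions: 16 (1.3 equiv), (−)-Ipc2BCl (1.2 equiv), Et3N, Et2O, −78 → 0 °C; 15, −78 → −20 °C; then MeOH/pH 7 buffer, rt (no peroxide)
Reagents that add atoms: 3-bromo-3-methylbutan-2-one (16), CC(=O)C(C)(C)Br
Why: Diisopinocampheylboron-mediated aldol addition in which the boron enolate of 16 (only its methyl group is enolisable) adds chemoselectively to the aldehyde and the (−)-Ipc ligands direct attack to the Re face to set (3R) by reagent control; the ketone is kept in excess over boron and the work-up is non-oxidative to spare the enol ether and the cyclobutanone.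

Step 9
Reactants: 17 (3R)-β-hydroxy ketone
Product: 18 C3 2-methylpropanoate (isobutyrate) of 17
Conditions: iPrCOCl, pyridine, DMAP (cat.), CH2Cl2, 0 °C → rt
Reagents that add atoms: 2-methylpropanoyl chloride, CC(C)C(Cl)=O
Why: DMAP-catalysed acylation installs the C3 ester of the target at once and removes the free hydroxyl that could otherwise displace the tertiary bromide.

Step 10
Reactants: 18 C3 isobutyrate bromo ketone
Product: 19 tricyclic hydroxy ketone (ring C closed by the C10–C11 bond; C10–OH syn to the C6–C8 bridge; C1 ketone)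
Conditions: SmI2 (2.5 equiv), THF, −78 °C; sat. aq. NH4Cl, −78 °C
Reagents that add atoms: none
Why: Intramolecular Reformatsky-type aldol reaction mediated by SmI2, in which reduction of the tertiary α-bromo ketone gives a trivalent samarium enolate regiospecifically at C11 that adds to the strained C10 carbonyl from the only face the C4 tether can reach, setting C10 with its oxygen syn to the bridge while the masked C6 cannot trigger ring opening.

Step 11
Reactants: 19 tricyclic hydroxy ketone
Product: 20 C10 methyl oxalate of 19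
Conditions: ClCOCO2Me, DMAP (2 equiv), CH2Cl2, 0 °C → rt
Reagents that add atoms: methyl chlorooxoacetate, COC(=O)C(Cl)=O
Why: Acyl transfer from the small, highly electrophilic oxalyl half-ester chloride to the tertiary cyclobutanol gives the mixed oxalate needed for radical C–O cleavage.

Step 12
Reactants: 20 C10 methyl oxalate
Product: 21 C10-deoxy tricyclic ketone (C10–H, 10S)
Conditions: Bu3SnH, (PhSe)2 (10 mol %), AIBN, PhMe, 100 °C
Reagents that add atoms: none
Why: Radical deoxygenation of a tertiary methyl oxalate (Barton-type) in which stannyl radical addition and β-scission give the C10 radical, which can accept hydrogen only on the face opposite C11 and is trapped by PhSeH formed in situ before a Dowd–Beckwith-type 1,2-acyl shift can compete.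

Step 13
Reactants: 21 C10-deoxy tricyclic ketone
Product: 22 (1R)-alcohol (C1–OH trans to the C3 ester)
Conditions: (S)-2-methyl-CBS-oxazaborolidine (20 mol %), catecholborane, PhMe, −78 → −40 °C; MeOH
Reagents that add atoms: none
Why: Corey–Bakshi–Shibata reduction in which the (S)-oxazaborolidine distinguishes the quaternary C11 flank from the C2 methylene and should deliver hydride to give the (1R)-alcohol, catecholborane leaving the enol ether and the ester untouched.

Step 14
Reactants: 22 (1R)-alcohol
Product: 23 C1 2-methylprop-2-enoate (methacrylate) of 22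
Conditions: methacryloyl chloride, Et3N, DMAP (cat.), BHT, CH2Cl2, 0 °C → rt
Reagents that add atoms: 2-methylprop-2-enoyl chloride, C=C(C)C(Cl)=O
Why: DMAP-catalysed acylation of the hindered secondary alcohol installs the second ester, and the trans-1,3 arrangement of the two oxygens on ring C should prevent acyl migration.

Step 15
Reactants: 23 C1 methacrylate
Product: 25 target CNP0214356.1, via C7 bromo ketone 24 (not isolated)
Conditions: NBS, NaHCO3, THF, −78 → 0 °C; solvent exchange; Li2CO3, LiBr, BHT, DMF, 100 °C
Reagents that add atoms: N-bromosuccinimide, O=C1CCC(=O)N1Br (bromine carried by 24 only and lost again as bromide)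
Why: Electrophilic bromination of the silyl enol ether at C7 from the face away from the C4 bridge followed by E2 dehydrobromination, chosen because the C8 hydrogen is anti to that bromide (a syn palladium- or selenoxide-based desaturation would find no syn β-hydrogen on the open face), with bromide exchange under LiBr correcting any C7 epimer.

**Compound list**

1 | methyl 3,3-dimethoxycyclobutane-1-carboxylate | COC(=O)C1CC(OC)(OC)C1 | starting material
2 | methyl 3,3-dimethoxy-1-methylcyclobutane-1-carboxylate | COC(=O)C1(C)CC(OC)(OC)C1 | intermediate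
3 | (3,3-dimethoxy-1-methylcyclobutyl)methanol | OCC1(C)CC(OC)(OC)C1 | intermediate
4 | [(3,3-dimethoxy-1-methylcyclobutyl)methoxy]tri(propan-2-yl)silane | COC1(OC)CC(C)(CO[Si](C(C)C)(C(C)C)C(C)C)C1 | intermediate (not isolated)
5 | 3-methyl-3-{[tri(propan-2-yl)silyl]oxymethyl}cyclobutan-1-one | O=C1CC(C)(CO[Si](C(C)C)(C(C)C)C(C)C)C1 | intermediate
6 | (2R,5R)-2,5-dimethylpyrrolidine | C[C@@H]1CC[C@@H](C)N1 | starting material
7 | (2E)-but-2-enoyl chloride | C/C=C/C(Cl)=O | starting material
8 | 1-[(2R,5R)-2,5-dimethylpyrrolidin-1-yl]-3-methyl-3-{[tri(propan-2-yl)silyl]oxymethyl}cyclobut-1-ene (both double-bond regioisomers, in equilibrium) | C[C@@H]1CC[C@@H](C)N1C2=CC(C)(CO[Si](C(C)C)(C(C)C)C(C)C)C2 | intermediate (not isolated)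
9 | N-crotonoyl enammonium chloride of 8 (productive regioisomer) | C/C=C/C(=O)[N+]1(C2=C[C@@](C)(CO[Si](C(C)C)(C(C)C)C(C)C)C2)[C@H](C)CC[C@H]1C.[Cl-] | intermediate (not isolated)
10 | ketene iminium chloride (C9–C8 bond formed) | O=C=C[C@@H](C)[C@H]1C(=[N+]2[C@H](C)CC[C@H]2C)C[C@]1(C)CO[Si](C(C)C)(C(C)C)C(C)C.[Cl-] | intermediate (not isolated)
11 | bicyclic keto iminium chloride (C10 iminium of 12) | CC(C)[Si](C(C)C)(C(C)C)OC[C@@]2(C)[C@@H]3C(=O)C[C@@H](C)[C@H]2C3=[N+]1[C@H](C)CC[C@H]1C.[Cl-] | intermediate (not isolated)
12 | (1R,4R,5R,7R)-4,7-dimethyl-7-{[tri(propan-2-yl)silyl]oxymethyl}bicyclo[3.1.1]heptane-2,6-dione (C6 and C10 ketones; C4 methyl syn to the C6–C8 bridge; C8 methyl toward C10) | CC(C)[Si](C(C)C)(C(C)C)OC[C@@]2(C)[C@@H]3C(=O)C[C@@H](C)[C@H]2C3=O | intermediate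
13 | (1R,4R,5R,7R)-7-(hydroxymethyl)-4,7-dimethylbicyclo[3.1.1]heptane-2,6-dione | OC[C@@]2(C)[C@@H]3C(=O)C[C@@H](C)[C@H]2C3=O | intermediate
14 | (1R,4R,5R,7R)-4,7-dimethyl-2,6-dioxobicyclo[3.1.1]heptane-7-carbaldehyde | O=C[C@@]2(C)[C@@H]3C(=O)C[C@@H](C)[C@H]2C3=O | intermediate
15 | C6 tert-butyldimethylsilyl enol ether of 14 (C6=C7) | O=C[C@@]2(C)[C@@H]3C(O[Si](C)(C)C(C)(C)C)=C[C@@H](C)[C@H]2C3=O | intermediate
16 | 3-bromo-3-methylbutan-2-one | CC(=O)C(C)(C)Br | starting material
17 | (3R)-β-hydroxy α′-bromo ketone (arm on C4: CH(OH)CH2C(=O)CBr(CH3)2) | CC(C)(Br)C(=O)C[C@@H](O)[C@@]2(C)[C@@H]3C(O[Si](C)(C)C(C)(C)C)=C[C@@H](C)[C@H]2C3=O | intermediate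
18 | C3 isobutyrate of 17 | CC(C)(Br)C(=O)C[C@@H](OC(=O)C(C)C)[C@@]2(C)[C@@H]3C(O[Si](C)(C)C(C)(C)C)=C[C@@H](C)[C@H]2C3=O | intermediate
19 | tricyclic hydroxy ketone (ring C closed; C10–OH; C1 ketone) | O=C1C[C@@H](OC(=O)C(C)C)[C@@]2(C)[C@@H]3C(O[Si](C)(C)C(C)(C)C)=C[C@@H](C)[C@H]2[C@]3(O)C1(C)C | intermediate
20 | C10 methyl oxalate of 19 | O=C1C[C@@H](OC(=O)C(C)C)[C@@]2(C)[C@@H]3C(O[Si](C)(C)C(C)(C)C)=C[C@@H](C)[C@H]2[C@]3(OC(=O)C(=O)OC)C1(C)C | intermediate
21 | C10-deoxy tricyclic ketone | O=C1C[C@@H](OC(=O)C(C)C)[C@@]2(C)[C@@H]3C(O[Si](C)(C)C(C)(C)C)=C[C@@H](C)[C@H]2[C@@H]3C1(C)C | intermediate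
22 | (1R)-alcohol | O[C@@H]1C[C@@H](OC(=O)C(C)C)[C@@]2(C)[C@@H]3C(O[Si](C)(C)C(C)(C)C)=C[C@@H](C)[C@H]2[C@@H]3C1(C)C | intermediate
23 | C1 methacrylate of 22 | C=C(C)C(=O)O[C@@H]1C[C@@H](OC(=O)C(C)C)[C@@]2(C)[C@@H]3C(O[Si](C)(C)C(C)(C)C)=C[C@@H](C)[C@H]2[C@@H]3C1(C)C | intermediate
24 | C7 bromo ketone (bromine on the face toward C10) | C=C(C)C(=O)O[C@@H]1C[C@@H](OC(=O)C(C)C)[C@@]2(C)[C@@H]3C(=O)[C@@H](Br)[C@@H](C)[C@H]2[C@@H]3C1(C)C | intermediate (not isolated)
25 | CNP0214356.1, (1R,3R,4R,5R,9R,10S) in the labels above | C=C(C)C(=O)O[C@@H]1C[C@@H](OC(=O)C(C)C)[C@@]2(C)[C@@H]3C(=O)C=C(C)[C@H]2[C@@H]3C1(C)C | target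

**Count and risks**

Total step count: 15. Longest linear sequence: 15 steps (1 → 25).

Steps most likely to fail:

Step 4 (the step that carries the label). Process at risk: after the [3,3] shift the ketene is intercepted by chloride or amine before C5 reaches it, so that the strained 1,3-dione never closes, or the bridge forms on both ring faces and at both α-carbons. Fallback: the four-membered ring is made instead of bridged, by an intramolecular vinylketene–alkene [2+2] cycloaddition, a reaction type established for 7,7-disubstituted bicyclo[3.1.1]heptan-6-ones. It does not set out from a compound of the route but replaces steps 1–4, starting from commercial methyl (2E)-3,7-dimethylocta-2,6-dienoate F1. Allylic oxidation (SeO2 cat., tBuOOH) at the (E)-methyl group gives methyl (2E,6E)-8-hydroxy-3,7-dimethylocta-2,6-dienoate F2, silylation gives TIPS ether F3 and LiOH gives the acid F4. Oxalyl chloride gives acid chloride F5. Et3N in refluxing toluene converts it to vinylketene F6, which adds across the C6=C7 alkene to give racemic 2-methylidene ketone F7, the (E)-alkene geometry placing CH3 syn to the three-carbon bridge. Ozonolysis gives racemic dione F8 (the analogue of 12 without the C8 methyl), TMSOTf/Et3N gives its silyl enol ether F9, and Pd(OAc)2 gives enedione F10; here a syn β-hydrogen on the open face is available. Me2CuLi should add methyl to C8 from the face away from the C4 bridge to give racemic 12, and preparative HPLC on a chiral stationary phase separates 12 from its antipode F11. The route is rejoined at 12.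

Step 10. Process at risk: electron transfer only removes bromine, the samarium enolate being protonated at C11 or taking over the C3 isobutyryl group, without attack on the crowded C10 carbonyl. Fallback: a copper hydride reductive aldol cyclisation, in which the C11 enolate is made by conjugate hydride delivery to an enone. It sets out from aldehyde 15. The same (−)-Ipc2BCl aldol, now with 3-methylbut-3-en-2-one, gives the (3R)-hydroxy isopropenyl ketone F12, and isobutyryl chloride/pyridine gives ester F13. [(Ph3P)CuH]6 in toluene adds hydride to the enone terminus, and the copper enolate formed at C11 closes onto C10 to give 19, where the route is rejoined.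

Step 11. Process at risk: the tertiary C10 hydroxyl, flanked by two bridgeheads and the quaternary C11, resists acyl transfer, or long exposure to DMAP eliminates the C3 isobutyrate. Fallback: a thiocarbonyl route through the alkoxide instead of acyl transfer to the neutral alcohol. It sets out from 19. Deprotonation with KN(SiMe3)2 at −78 °C, capture of the alkoxide by the small linear electrophile CS2 and S-methylation with MeI give xanthate F14. Under the tin hydride conditions of step 12 this undergoes Barton–McCombie cleavage to 21, where the route is rejoined.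

Further compounds
F1 | step 4 | methyl (2E)-3,7-dimethylocta-2,6-dienoate | COC(=O)/C=C(\C)CCC=C(C)C
F2 | step 4 | methyl (2E,6E)-8-hydroxy-3,7-dimethylocta-2,6-dienoate | COC(=O)/C=C(\C)CC/C=C(\C)CO
F3 | step 4 | methyl (2E,6E)-3,7-dimethyl-8-{[tri(propan-2-yl)silyl]oxy}octa-2,6-dienoate | COC(=O)/C=C(\C)CC/C=C(\C)CO[Si](C(C)C)(C(C)C)C(C)C
F4 | step 4 | (2E,6E)-3,7-dimethyl-8-{[tri(propan-2-yl)silyl]oxy}octa-2,6-dienoic acid | OC(=O)/C=C(\C)CC/C=C(\C)CO[Si](C(C)C)(C(C)C)C(C)C
F5 | step 4 | acid chloride of F4 | ClC(=O)/C=C(\C)CC/C=C(\C)CO[Si](C(C)C)(C(C)C)C(C)C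
F6 | step 4 | vinylketene from F5 | O=C=CC(=C)CC/C=C(\C)CO[Si](C(C)C)(C(C)C)C(C)C
F7 | step 4 | racemic 7-methyl-2-methylidene-7-{[tri(propan-2-yl)silyl]oxymethyl}bicyclo[3.1.1]heptan-6-one (enantiomer drawn leads to 12) | CC(C)[Si](C(C)C)(C(C)C)OC[C@@]2(C)[C@@H]3C(=C)CC[C@H]2C3=O
F8 | step 4 | racemic 7-methyl-7-{[tri(propan-2-yl)silyl]oxymethyl}bicyclo[3.1.1]heptane-2,6-dione | CC(C)[Si](C(C)C)(C(C)C)OC[C@@]2(C)[C@@H]3C(=O)CC[C@H]2C3=O
F9 | step 4 | racemic C6 trimethylsilyl enol ether of F8 | CC(C)[Si](C(C)C)(C(C)C)OC[C@@]2(C)[C@@H]3C(O[Si](C)(C)C)=CC[C@H]2C3=O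
F10 | step 4 | racemic 7-methyl-7-{[tri(propan-2-yl)silyl]oxymethyl}bicyclo[3.1.1]hept-3-ene-2,6-dione | CC(C)[Si](C(C)C)(C(C)C)OC[C@@]2(C)[C@@H]3C(=O)C=C[C@H]2C3=O
F11 | step 4 | antipode of 12 | CC(C)[Si](C(C)C)(C(C)C)OC[C@]2(C)[C@H]3C(=O)C[C@H](C)[C@@H]2C3=O
F12 | step 10 | (3R)-β-hydroxy isopropenyl ketone | C=C(C)C(=O)C[C@@H](O)[C@@]2(C)[C@@H]3C(O[Si](C)(C)C(C)(C)C)=C[C@@H](C)[C@H]2C3=O
F13 | step 10 | C3 isobutyrate of F12 | C=C(C)C(=O)C[C@@H](OC(=O)C(C)C)[C@@]2(C)[C@@H]3C(O[Si](C)(C)C(C)(C)C)=C[C@@H](C)[C@H]2C3=O
F14 | step 11 | C10 O-alkyl S-methyl xanthate of 19 | O=C1C[C@@H](OC(=O)C(C)C)[C@@]2(C)[C@@H]3C(O[Si](C)(C)C(C)(C)C)=C[C@@H](C)[C@H]2[C@]3(OC(=S)SC)C1(C)C
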